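The easy step is to take, at each reading, the fraction u of the charge that is not yet product and to form k = −ln(u)/t, with t the time. Call k the running constant (the field's apparent first-order constant); a plain first-order flask keeps it flat.

| setting | Saturday's | Friday's | eta | zeta |
|---|---|---|---|---|
| starting material | 8.2 mM | 13 mM | 10 mM | 20 mM |
| temperature | 95 °C | 106 °C | 100 °C | 100 °C |
| remark | run made earlier | run made earlier |  |  |
| time |  |  | 2.5 h | 10 h |

| run | time / h | product / % |
|---|---|---|
| Saturday's | 0.833 | 8 |
| Saturday's | 1.50 | 17 |
| Saturday's | 2.50 | 24 |
| Saturday's | 3.00 | 29 |
| Saturday's | 4.00 | 39 |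
| Saturday's | 5.00 | 46 |
| Friday's | 0.417 | 11 |
| Friday's | 0.667 | 20 |
| Friday's | 1.00 | 28 |
| Friday's | 2.00 | 51 |
| Friday's | 3.00 | 69 |
| Friday's | 5.00 | 88 |

(each reading ± 1.5 percentage points)

1. which one finishes higher in amount of product, in percent of the starting material charged ("neither" within 2 percentage points) (eta / zeta / neither)
2. amount of product at the end, in percent of the starting material charged, eta
3. amount of product at the end, in percent of the starting material charged, zeta

- a reading or a percentage of product counts all its forms, free or not

Now read down the tables. Saturday's first row gives k = 0.100 h⁻¹ and its last row 0.123 h⁻¹, a gap that a scatter of 1.5 percentage points on so small a reading can cover. Friday's first row gives 0.279 h⁻¹ and its last row 0.424 h⁻¹, so there the constant climbs down the table.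

Both last rows stand at the same time, 5.00 h, so they serve as anchors. An equal ratio per degree between them gives, at 100 °C, kb = 0.216 h⁻¹, the running constant of the bath. Both new flasks stand at that temperature. Eta has kb·t = 0.540, so 1 − exp(−kb·t) gives 41.7% product. Zeta has kb·t = 2.16, which gives 88.5%.

The drift tempers the second figure. Friday's constant sits lower early on, and zeta's charge of 20 mM is higher than that of either run, so zeta's figure leans high. Even so, the gap of 47 points stays far wider than the margin, and zeta finishes higher.

The forecast, finding “no sign of a plateau”, gave 40% (33% to 47%) for eta and 85% (75% to 93%) for zeta, both below this reckoning, and named zeta.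

The flask gives 39.3% for eta and 84.7% for zeta, so zeta finishes higher.

    starting material + product ⇌ idle adduct, settled at all times (K = 99.0 M⁻¹, ΔH = −63.0 kJ mol⁻¹)
    starting material → product, rate k2*[starting material]/(1 + ([starting material]/sat2)) (11.0 mM, k = 0.350 h⁻¹, Ea = 128 kJ mol⁻¹)
    crystals ⇌ product, rate k3*(cs3 - [product]) while solid is left; crystals form when [product] > cs3 (solubility = 0.310 mM, k = 12.0 h⁻¹)
    (constants at 100 °C)

At the end of zeta, 14.7% of the charge is still starting material, and crystals hold 82.2%, counted in product. Zeta's product, put through the same formula, reads k = 0.188 h⁻¹, lower than kb. The neighbour flask, zeta with 5.0 mM of starting material, gives 94.9% product, which reads k = 0.297 h⁻¹, higher than kb.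

Readings and results are calculated for substances that don't exist; scatter was added.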